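**Strategy**

Ring C is taken apart at O1–C8a, C4–C4a and O1–C2, which leads back to a 3,5-dioxygenated benzyne and a β-methoxyacrylic acid that already carries both prenyl ethers. The feature used is the ortho relationship in ring A between C8a, which bears the pyranone oxygen O1, and C4a, which bears the C4 carbonyl and is flanked by the oxygenated C5: an alkoxy-flanked aryne takes up a carboxylate oxygen at its remote terminus and the acyl carbon at the near one. One operation thus makes the aryl ether, the aryl ketone and the pyranone. The precursors are a bis-MOM silylaryl triflate and (E)-3-methoxy-2-(prenyloxy)-3-[4-(prenyloxy)phenyl]acrylic acid; C8 is methoxylated afterwards through the free 5-phenol.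

Key step: step 10

Abbreviations: prenyl = 3-methylbut-2-en-1-yl; MOM = methoxymethyl; TBS = tert-butyldimethylsilyl; CDI = 1,1'-carbonyldiimidazole; CSA = camphorsulfonic acid.

Assumption: the O-methylation of step 8 may give either alkene isomer of 18 or a mixture; the E isomer is drawn and carried, and the geometry has no bearing on step 10 because C2 passes through a tetrahedral adduct. The target has no stereocentre; the single stereocentre of racemic 17 is erased in step 8.

**Route**

Step 1
Reactants: 1 phloroglucinol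
Product: 2 3,5-bis(methoxymethoxy)phenol
Conditions: MOMCl (2.1 equiv), i-Pr2NEt, DMF, 0 °C → rt; chromatography
Reagents that add atoms: chloromethyl methyl ether, COCCl
Why: Williamson-type O-alkylation of the phenoxide by the reactive chloromethyl ether; the three hydroxyls are equivalent, so the bis-ether forms statistically and is separated from the mono- and tris-ethers.

Step 2
Reactants: 2 3,5-bis(methoxymethoxy)phenol
Product: 3 3,5-bis(methoxymethoxy)phenyl N-isopropylcarbamate
Conditions: i-PrNCO, Et3N (cat.), CH2Cl2, rt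
Reagents that add atoms: isopropyl isocyanate, CC(C)N=C=O
Why: base-catalysed addition of the phenol to the isocyanate (carbamoylation) installs a removable ortho-directing group.

Step 3
Reactants: 3 3,5-bis(methoxymethoxy)phenyl N-isopropylcarbamate
Product: 7 3,5-bis(methoxymethoxy)-2-(trimethylsilyl)phenyl N-isopropylcarbamate, via N-silyl carbamate 4 (not isolated), via aryllithium 5 (not isolated), via bis-silyl carbamate 6 (not isolated)
Conditions: TBSOTf (1.05 equiv), TMEDA, Et2O, 0 °C → rt; n-BuLi, TMEDA, −78 °C; Me3SiCl, −78 °C → rt; aq. NH4Cl–MeOH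
Reagents that add atoms: chlorotrimethylsilane, C[Si](C)(C)Cl
Why: directed ortho-metalation, in which transient N-silylation makes the carbamate a strong directing group, lithiation occurs at C2 where carbamate and MOM ether cooperate (C2 and C6 are equivalent), the silyl chloride traps the anion at −78 °C before an anionic Fries shift can set in, and the N–Si bond is hydrolysed on work-up.

Step 4
Reactants: 7 3,5-bis(methoxymethoxy)-2-(trimethylsilyl)phenyl N-isopropylcarbamate
Product: 9 3,5-bis(methoxymethoxy)-2-(trimethylsilyl)phenyl trifluoromethanesulfonate, via silylphenol 8 (not isolated)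
Conditions: DBU, Et2NH, MeCN, 40 °C; then PhNTf2, rt
Reagents that add atoms: N-phenylbis(trifluoromethanesulfonimide), O=S(=O)(N(c1ccccc1)S(=O)(=O)C(F)(F)F)C(F)(F)F
Why: E1cB cleavage of the N–H carbamate releases the phenoxide and isopropyl isocyanate (trapped by diethylamine), and the phenoxide is triflated in the same pot by the mild triflimide, so the protodesilylation-prone o-silylphenol is never isolated.

Step 5
Reactants: 10 methyl glycolate, 11 prenyl bromide
Product: 12 methyl 2-(prenyloxy)acetate
Conditions: NaH, n-Bu4NI (cat.), THF, 0 °C → rt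
Reagents that add atoms: none
Why: Williamson ether synthesis, with SN2 attack of the sodium alkoxide at the primary allylic carbon of the bromide.

Step 6
Reactants: 13 methyl 4-hydroxybenzoate, 11 prenyl bromide
Product: 15 4-(prenyloxy)benzoic acid, via methyl 4-(prenyloxy)benzoate 14 (not isolated)
Conditions: K2CO3, DMF, rt; then NaOH, MeOH–H2O, 60 °C; cold aq. citric acid to pH 4
Reagents that add atoms: sodium hydroxide, [Na+].[OH-]
Why: phenoxide O-alkylation (Williamson) followed by ester saponification in the same pot, both under basic conditions to which the prenyl ether is inert.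

Step 7
Reactants: 15 4-(prenyloxy)benzoic acid, 12 methyl 2-(prenyloxy)acetate
Product: 17 methyl 3-oxo-2-(prenyloxy)-3-[4-(prenyloxy)phenyl]propanoate (racemic), via acylimidazole 16 (not isolated)
Conditions: 15, CDI, THF, rt; transferred into 12 (3 equiv), LiN(SiMe3)2 (3 equiv), THF, −78 °C; AcOH quench at −78 °C
Reagents that add atoms: none
Why: crossed Claisen condensation in which the lithium enolate of the glycolate ester is C-acylated by the acylimidazole at −78 °C, a temperature at which the [2,3]-Wittig shift of the α-prenyloxy enolate is slow, while the surplus enolate absorbs the imidazole N–H and the acidic product and the acylimidazole avoids the HCl of an acid chloride preparation.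

Step 8
Reactants: 17 methyl 3-oxo-2-(prenyloxy)-3-[4-(prenyloxy)phenyl]propanoate
Product: 18 methyl (E)-3-methoxy-2-(prenyloxy)-3-[4-(prenyloxy)phenyl]acrylate
Conditions: Cs2CO3, Me2SO4, DMF, 0 °C → rt
Reagents that add atoms: dimethyl sulfate, COS(=O)(=O)OC
Why: O-alkylation of a β-keto ester enolate, favoured over C-alkylation by the hard methyl donor, the dissociated cesium enolate in DMF and the fully substituted α-carbon.

Step 9
Reactants: 18 methyl (E)-3-methoxy-2-(prenyloxy)-3-[4-(prenyloxy)phenyl]acrylate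
Product: 19 (E)-3-methoxy-2-(prenyloxy)-3-[4-(prenyloxy)phenyl]acrylic acid
Conditions: LiOH·H2O, THF–MeOH–H2O, 45 °C; then aq. citric acid, 0 °C, pH 4
Reagents that add atoms: lithium hydroxide, [Li+].[OH-]
Why: ester saponification by acyl–oxygen cleavage, with the donor-substituted C3 unreactive toward hydroxide at this temperature and a mild acidification that leaves the enol ether and the prenyl ethers intact.

Step 10
Reactants: 9 3,5-bis(methoxymethoxy)-2-(trimethylsilyl)phenyl trifluoromethanesulfonate, 19 (E)-3-methoxy-2-(prenyloxy)-3-[4-(prenyloxy)phenyl]acrylic acid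
Product: 22 5,7-bis(methoxymethoxy)-3-(prenyloxy)-2-[4-(prenyloxy)phenyl]-4H-chromen-4-one, via aryne 20 (not isolated), via cesium acylphenoxide 21 (not isolated)
Conditions: CsF (4 equiv), 9 (1.5 equiv), THF, 125 °C, sealed tube
Reagents that add atoms: none
Why: Fluoride strips the silyl group from 9 and triflate departs, giving aryne 20; the cesium salt of 19 bonds through a carboxylate oxygen to the aryne carbon that becomes C8a, the resulting C4a carbanion adds to the neighbouring ester carbonyl, and collapse of this strained four-membered alkoxide breaks the original acyl–oxygen bond to leave the ketone-bearing phenoxide 21. The closest known reaction is the fluoride-induced insertion of arynes into the C–O bond of carboxylic acids, which gives o-hydroxyaryl ketones and, with unsaturated acids, goes on to chromanones and flavones. Ring C closes when the phenoxide oxygen of 21 adds to C2 of the β-methoxy enone in a 6-endo-trig conjugate addition and methoxide is expelled, so E and Z acid give the same flavone. No stereocentre is formed. The step needs the carboxylate at C8a and not at C4a, which the σ-withdrawing MOM-oxygen on the carbon next to the aryne (the future C5) secures by polarising the triple bond so that nucleophiles enter at the remote terminus and the charge develops ortho to oxygen. It also needs acyl transfer to outrun protonation of the aryl anion, which the aprotic medium and the high temperature favour, and the basic, non-oxidising conditions leave the MOM and prenyl ethers in place.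

Step 11
Reactants: 22 5,7-bis(methoxymethoxy)-3-(prenyloxy)-2-[4-(prenyloxy)phenyl]-4H-chromen-4-one
Product: 23 5-hydroxy-7-(methoxymethoxy)-3-(prenyloxy)-2-[4-(prenyloxy)phenyl]-4H-chromen-4-one
Conditions: CSA (0.2 equiv), MeOH–CH2Cl2, 0 °C → rt; Et3N quench
Reagents that add atoms: none
Why: acid-catalysed acetal methanolysis that is selective for the peri 5-O-MOM group, whose cleavage is assisted by the C4 carbonyl, while the unassisted 7-O-MOM group and the prenyl ethers should not respond to catalytic acid at room temperature.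

Step 12
Reactants: 23 5-hydroxy-7-(methoxymethoxy)-3-(prenyloxy)-2-[4-(prenyloxy)phenyl]-4H-chromen-4-one
Product: 25 5-hydroxy-8-methoxy-7-(methoxymethoxy)-3-(prenyloxy)-2-[4-(prenyloxy)phenyl]-4H-chromen-4-one, via quinone monoketal 24 (not isolated)
Conditions: PhI(OAc)2 (2.2 equiv), MeOH, 0 °C; then Zn dust, AcOH, 0 °C → rt
Reagents that add atoms: methanol, CO
Why: hypervalent-iodine oxidative dearomatisation of a para-unsubstituted phenol in methanol delivers methanol twice to C8 (para to O5 and activated by O7 and O1) to give the quinone monoketal, and zinc reduction of the dienone expels one methoxide and restores the aromatic ring as the 8-methoxy-5-phenol.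

Step 13
Reactants: 25 5-hydroxy-8-methoxy-7-(methoxymethoxy)-3-(prenyloxy)-2-[4-(prenyloxy)phenyl]-4H-chromen-4-one
Product: 27 5,7-dihydroxy-8-methoxy-3-(prenyloxy)-2-[4-(prenyloxy)phenyl]-4H-chromen-4-one, via bis(trimethylsilyl) ether 26 (not isolated)
Conditions: Me3SiOTf (3 equiv), 2,2'-bipyridyl (5 equiv), MeCN, 0 °C → rt; then H2O, rt
Reagents that add atoms: none
Why: non-protic cleavage of an aromatic MOM ether, in which the silyl triflate–bipyridyl pair exchanges the acetal for a trimethylsilyl ether (the methoxymethyl unit passes to the pyridine) and water then frees the phenols, so the allylic prenyl ethers never meet the strong protic acid that an unassisted aryl MOM ether would otherwise require.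

**Compound list**

1 | phloroglucinol | Oc1cc(O)cc(O)c1 | starting material
2 | 3,5-bis(methoxymethoxy)phenol | COCOc1cc(O)cc(OCOC)c1 | intermediate
3 | 3,5-bis(methoxymethoxy)phenyl N-isopropylcarbamate | COCOc1cc(OCOC)cc(OC(=O)NC(C)C)c1 | intermediate
4 | 3,5-bis(methoxymethoxy)phenyl N-(tert-butyldimethylsilyl)-N-isopropylcarbamate, formed in the flask | COCOc1cc(OCOC)cc(OC(=O)N(C(C)C)[Si](C)(C)C(C)(C)C)c1 | intermediate
5 | 2-lithio derivative of 4 (lithium at the ring carbon between the carbamate and a MOM ether), formed in the flask | COCOc1cc(OCOC)c([Li])c(OC(=O)N(C(C)C)[Si](C)(C)C(C)(C)C)c1 | intermediate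
6 | 3,5-bis(methoxymethoxy)-2-(trimethylsilyl)phenyl N-(tert-butyldimethylsilyl)-N-isopropylcarbamate, formed in the flask | COCOc1cc(OCOC)c([Si](C)(C)C)c(OC(=O)N(C(C)C)[Si](C)(C)C(C)(C)C)c1 | intermediate
7 | 3,5-bis(methoxymethoxy)-2-(trimethylsilyl)phenyl N-isopropylcarbamate | COCOc1cc(OCOC)c([Si](C)(C)C)c(OC(=O)NC(C)C)c1 | intermediate
8 | 3,5-bis(methoxymethoxy)-2-(trimethylsilyl)phenol, present as its DBU salt in the flask | COCOc1cc(O)c([Si](C)(C)C)c(OCOC)c1 | intermediate
9 | 3,5-bis(methoxymethoxy)-2-(trimethylsilyl)phenyl trifluoromethanesulfonate | COCOc1cc(OCOC)c([Si](C)(C)C)c(OS(=O)(=O)C(F)(F)F)c1 | intermediate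
10 | methyl glycolate | COC(=O)CO | starting material
11 | prenyl bromide (1-bromo-3-methylbut-2-ene) | CC(C)=CCBr | starting material
12 | methyl 2-(prenyloxy)acetate | COC(=O)COCC=C(C)C | intermediate
13 | methyl 4-hydroxybenzoate | COC(=O)c1ccc(O)cc1 | starting material
14 | methyl 4-(prenyloxy)benzoate, formed in the flask | COC(=O)c1ccc(OCC=C(C)C)cc1 | intermediate
15 | 4-(prenyloxy)benzoic acid | OC(=O)c1ccc(OCC=C(C)C)cc1 | intermediate
16 | 1-[4-(prenyloxy)benzoyl]imidazole, formed in the flask | O=C(c1ccc(OCC=C(C)C)cc1)n1ccnc1 | intermediate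
17 | methyl 3-oxo-2-(prenyloxy)-3-[4-(prenyloxy)phenyl]propanoate, racemic | COC(=O)C(OCC=C(C)C)C(=O)c1ccc(OCC=C(C)C)cc1 | intermediate
18 | methyl (E)-3-methoxy-2-(prenyloxy)-3-[4-(prenyloxy)phenyl]acrylate | CO/C(=C(/OCC=C(C)C)C(=O)OC)c1ccc(OCC=C(C)C)cc1 | intermediate
19 | (E)-3-methoxy-2-(prenyloxy)-3-[4-(prenyloxy)phenyl]acrylic acid | CO/C(=C(/OCC=C(C)C)C(=O)O)c1ccc(OCC=C(C)C)cc1 | intermediate
20 | 3,5-bis(methoxymethoxy)benzyne (1,2-didehydro-3,5-bis(methoxymethoxy)benzene), formed in the flask | COCOC1=CC(OCOC)=CC#C1 | intermediate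
21 | cesium 3,5-bis(methoxymethoxy)-2-{(E)-3-methoxy-2-(prenyloxy)-3-[4-(prenyloxy)phenyl]acryloyl}phenoxide, formed in the flask | [Cs+].CO/C(=C(/OCC=C(C)C)C(=O)c1c([O-])cc(OCOC)cc1OCOC)c1ccc(OCC=C(C)C)cc1 | intermediate
22 | 5,7-bis(methoxymethoxy)-3-(prenyloxy)-2-[4-(prenyloxy)phenyl]-4H-chromen-4-one | COCOc1cc(OCOC)c2c(=O)c(OCC=C(C)C)c(-c3ccc(OCC=C(C)C)cc3)oc2c1 | intermediate
23 | 5-hydroxy-7-(methoxymethoxy)-3-(prenyloxy)-2-[4-(prenyloxy)phenyl]-4H-chromen-4-one | COCOc1cc(O)c2c(=O)c(OCC=C(C)C)c(-c3ccc(OCC=C(C)C)cc3)oc2c1 | intermediate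
24 | 8,8-dimethoxy-7-(methoxymethoxy)-3-(prenyloxy)-2-[4-(prenyloxy)phenyl]-4H-chromene-4,5(8H)-dione, formed in the flask | COCOC1=CC(=O)C2=C(OC(-c3ccc(OCC=C(C)C)cc3)=C(OCC=C(C)C)C2=O)C1(OC)OC | intermediate
25 | 5-hydroxy-8-methoxy-7-(methoxymethoxy)-3-(prenyloxy)-2-[4-(prenyloxy)phenyl]-4H-chromen-4-one | COCOc1cc(O)c2c(=O)c(OCC=C(C)C)c(-c3ccc(OCC=C(C)C)cc3)oc2c1OC | intermediate
26 | 8-methoxy-3-(prenyloxy)-2-[4-(prenyloxy)phenyl]-5,7-bis(trimethylsilyloxy)-4H-chromen-4-one, formed in the flask | COc1c(O[Si](C)(C)C)cc(O[Si](C)(C)C)c2c(=O)c(OCC=C(C)C)c(-c3ccc(OCC=C(C)C)cc3)oc12 | intermediate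
27 | 5,7-dihydroxy-8-methoxy-3-(prenyloxy)-2-[4-(prenyloxy)phenyl]-4H-chromen-4-one (5,7-dihydroxy-8-methoxy-3,4'-diprenyloxyflavone) | COc1c(O)cc(O)c2c(=O)c(OCC=C(C)C)c(-c3ccc(OCC=C(C)C)cc3)oc12 | target

**Step count and risk**

Total step count: 13. Longest linear sequence: 8 steps (steps 1–4 and 10–13 from phloroglucinol, or steps 6–13 from methyl 4-hydroxybenzoate).

Steps most likely to fail:

1. Step 10. The C4a carbanion may be protonated before it reaches the acyl carbon, which would stop at the aryl ester with no C–C bond. The carboxylate may also add at the wrong aryne terminus, or the prenyl ethers (the acid is an allyl vinyl ether) may undergo thermal [3,3] shifts at 125 °C. The fallback sets out from 1 and 19 and returns to the route at 22. Exhaustive protection of 1 (MOMCl, NaH, DMF) would give 1,3,5-tris(methoxymethoxy)benzene F1, which n-BuLi (THF, 0 °C) should lithiate between two MOM ethers to 2,4,6-tris(methoxymethoxy)phenyllithium F2. Acid 19 would be converted (MeNHOMe·HCl, EDC·HCl, i-Pr2NEt, CH2Cl2) into the Weinreb amide (E)-N,3-dimethoxy-N-methyl-2-(prenyloxy)-3-[4-(prenyloxy)phenyl]acrylamide F3. Addition of F2 to F3 at −78 °C should stop at the ketone (E)-3-methoxy-2-(prenyloxy)-3-[4-(prenyloxy)phenyl]-1-[2,4,6-tris(methoxymethoxy)phenyl]prop-2-en-1-one F4. Catalytic CSA in MeOH at 0 °C should remove one of the two ketone-assisted ortho acetals to give (E)-1-[2-hydroxy-4,6-bis(methoxymethoxy)phenyl]-3-methoxy-2-(prenyloxy)-3-[4-(prenyloxy)phenyl]prop-2-en-1-one F5, the free phenol of 21. K2CO3 in MeOH should then close ring C by the same addition–elimination and give 22.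

2. Step 12. Ligand exchange at iodine by the hydrogen-bonded 5-hydroxyl may be slow, so that methanol attack at C6, oxidation of the prenyl alkenes or incomplete reductive aromatisation competes. The fallback sets out from 23 and returns at 25. Teuber oxidation with (KSO3)2NO (KH2PO4 buffer, acetone–H2O, rt) should give the p-quinone 7-(methoxymethoxy)-3-(prenyloxy)-2-[4-(prenyloxy)phenyl]-4H-chromene-4,5,8-trione F6. Na2S2O4 (EtOAc–H2O) should reduce it to 5,8-dihydroxy-7-(methoxymethoxy)-3-(prenyloxy)-2-[4-(prenyloxy)phenyl]-4H-chromen-4-one F7. MeI (1 equiv) with K2CO3 in acetone under argon should methylate only the non-chelated 8-hydroxyl and give 25.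

3. Step 13. Acetal exchange at the non-chelated O7, which in 25 is hemmed in by the new 8-methoxy group, may be slow, and prolonged exposure to the silyl triflate may then erode the prenyl ethers. The fallback sets out from 23, where O7 is unhindered, and returns at 27. It still relies on the same silyl triflate–bipyridyl exchange in the presence of the prenyl ethers, so it answers only the steric problem, but its last step is a fluoride desilylation that cannot touch them. The same exchange (Me3SiOTf, 2,2'-bipyridyl, MeCN) applied to 23 should give 3-(prenyloxy)-2-[4-(prenyloxy)phenyl]-5,7-bis(trimethylsilyloxy)-4H-chromen-4-one F8, hydrolysed on work-up to 5,7-dihydroxy-3-(prenyloxy)-2-[4-(prenyloxy)phenyl]-4H-chromen-4-one F9. i-Pr3SiCl and imidazole (DMF, 0 °C) should silylate only the non-chelated hydroxyl and give 5-hydroxy-3-(prenyloxy)-2-[4-(prenyloxy)phenyl]-7-(triisopropylsilyloxy)-4H-chromen-4-one F10. PhI(OAc)2 in MeOH should lead to 8,8-dimethoxy-3-(prenyloxy)-2-[4-(prenyloxy)phenyl]-7-(triisopropylsilyloxy)-4H-chromene-4,5(8H)-dione F11, and Zn with AcOH to 5-hydroxy-8-methoxy-3-(prenyloxy)-2-[4-(prenyloxy)phenyl]-7-(triisopropylsilyloxy)-4H-chromen-4-one F12. n-Bu4NF buffered with AcOH (THF, 0 °C) should then give 27, and any material desilylated earlier converges on the same product.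

**Further compounds**

F1 | step 10 | 1,3,5-tris(methoxymethoxy)benzene | COCOc1cc(OCOC)cc(OCOC)c1
F2 | step 10 | 2,4,6-tris(methoxymethoxy)phenyllithium | [Li]c1c(OCOC)cc(OCOC)cc1OCOC
F3 | step 10 | (E)-N,3-dimethoxy-N-methyl-2-(prenyloxy)-3-[4-(prenyloxy)phenyl]acrylamide | CO/C(=C(/OCC=C(C)C)C(=O)N(C)OC)c1ccc(OCC=C(C)C)cc1
F4 | step 10 | (E)-3-methoxy-2-(prenyloxy)-3-[4-(prenyloxy)phenyl]-1-[2,4,6-tris(methoxymethoxy)phenyl]prop-2-en-1-one | CO/C(=C(/OCC=C(C)C)C(=O)c1c(OCOC)cc(OCOC)cc1OCOC)c1ccc(OCC=C(C)C)cc1
F5 | step 10 | (E)-1-[2-hydroxy-4,6-bis(methoxymethoxy)phenyl]-3-methoxy-2-(prenyloxy)-3-[4-(prenyloxy)phenyl]prop-2-en-1-one | CO/C(=C(/OCC=C(C)C)C(=O)c1c(O)cc(OCOC)cc1OCOC)c1ccc(OCC=C(C)C)cc1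
F6 | step 12 | 7-(methoxymethoxy)-3-(prenyloxy)-2-[4-(prenyloxy)phenyl]-4H-chromene-4,5,8-trione | COCOC1=CC(=O)C2=C(OC(-c3ccc(OCC=C(C)C)cc3)=C(OCC=C(C)C)C2=O)C1=O
F7 | step 12 | 5,8-dihydroxy-7-(methoxymethoxy)-3-(prenyloxy)-2-[4-(prenyloxy)phenyl]-4H-chromen-4-one | COCOc1cc(O)c2c(=O)c(OCC=C(C)C)c(-c3ccc(OCC=C(C)C)cc3)oc2c1O
F8 | step 13 | 3-(prenyloxy)-2-[4-(prenyloxy)phenyl]-5,7-bis(trimethylsilyloxy)-4H-chromen-4-one | C[Si](C)(C)Oc1cc(O[Si](C)(C)C)c2c(=O)c(OCC=C(C)C)c(-c3ccc(OCC=C(C)C)cc3)oc2c1
F9 | step 13 | 5,7-dihydroxy-3-(prenyloxy)-2-[4-(prenyloxy)phenyl]-4H-chromen-4-one | Oc1cc(O)c2c(=O)c(OCC=C(C)C)c(-c3ccc(OCC=C(C)C)cc3)oc2c1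
F10 | step 13 | 5-hydroxy-3-(prenyloxy)-2-[4-(prenyloxy)phenyl]-7-(triisopropylsilyloxy)-4H-chromen-4-one | CC(C)[Si](Oc1cc(O)c2c(=O)c(OCC=C(C)C)c(-c3ccc(OCC=C(C)C)cc3)oc2c1)(C(C)C)C(C)C
F11 | step 13 | 8,8-dimethoxy-3-(prenyloxy)-2-[4-(prenyloxy)phenyl]-7-(triisopropylsilyloxy)-4H-chromene-4,5(8H)-dione | COC1(OC)C(O[Si](C(C)C)(C(C)C)C(C)C)=CC(=O)C2=C1OC(-c1ccc(OCC=C(C)C)cc1)=C(OCC=C(C)C)C2=O
F12 | step 13 | 5-hydroxy-8-methoxy-3-(prenyloxy)-2-[4-(prenyloxy)phenyl]-7-(triisopropylsilyloxy)-4H-chromen-4-one | COc1c(O[Si](C(C)C)(C(C)C)C(C)C)cc(O)c2c(=O)c(OCC=C(C)C)c(-c3ccc(OCC=C(C)C)cc3)oc12
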